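The route rests on cutting the ten-membered carbocycle (C1–C10) at its 2-methylene-1,3-diene, C15=C4–C5=C6: this unit is what an endo ring-closing enyne metathesis makes from a C4≡C5 terminal alkyne and a C6 vinyl group. The final step therefore closes the carbocycle, installs the exocyclic methylene and sets the Z ring alkene in one operation, exploiting the chroman ring, which holds the two reacting chains trans on the adjacent carbons C1 and C10. The precursor is the complete diformyl-dihydroxy-isobutylchroman bearing a butynyl arm on C1 and a vinyl-substituted tertiary-carbinol arm on C10, assembled from geraniol by two asymmetric epoxidations and an aryl-ether/Friedel–Crafts chroman synthesis.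

Key step: step 16

Remark on locants: C1–C10 are the carbons of the ten-membered ring, C15 the exocyclic methylene carbon, C11 the carbinol carbon and C1′ the benzylic carbon bearing isobutyl. Intermediates are also named as chromans (O1, C2 = C10, C3 = C1, C4 = C1′).

Step 1
Reactants: 1 geraniol
Product: 2 (2R,3R)-2,3-epoxygeraniol
Conditions: Ti(OiPr)4 (10 mol%), D-(−)-diethyl tartrate (12 mol%), t-BuOOH, 4 Å MS, CH2Cl2, −20 °C
Reagents that add atoms: tert-butyl hydroperoxide, CC(C)(C)OO
Why: Sharpless asymmetric epoxidation of the allylic alcohol, in which the titanium/D-(−)-tartrate complex delivers oxygen to one face of the 2,3-alkene only, fixing both epoxide carbons (the future C10 and, after inversion, C1) and leaving the remote trisubstituted alkene untouched.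

Step 2
Reactants: 2 (2R,3R)-2,3-epoxygeraniol; 3 (4-bromobut-1-yn-1-yl)trimethylsilane
Product: 5 (2S,3R)-3,7-dimethyl-2-[4-(trimethylsilyl)but-3-yn-1-yl]oct-6-ene-1,3-diol, via Grignard reagent 4 (not isolated)
Conditions: 3 (3 equiv), Mg, THF, rt; then CuI (10 mol%), 2, THF, −40 → 0 °C; aq. NH4Cl
Reagents that add atoms: none
Why: Copper-catalysed Grignard (cuprate) opening of a 2,3-epoxy alcohol, in which the 3,3-disubstituted epoxide is attacked in SN2 fashion at its less substituted carbon with inversion, so that anti addition across the former E-alkene gives the relative configuration needed for trans chains on C1 and C10.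

Step 3
Reactants: 5 (2S,3R)-3,7-dimethyl-2-[4-(trimethylsilyl)but-3-yn-1-yl]oct-6-ene-1,3-diol
Product: 6 (2S,3R)-1-[(4-methoxybenzyl)oxy]-3,7-dimethyl-2-[4-(trimethylsilyl)but-3-yn-1-yl]oct-6-en-3-ol
Conditions: NaH (1.05 equiv), 4-methoxybenzyl chloride, n-Bu4NI (cat.), THF, 0 °C → rt
Reagents that add atoms: 4-methoxybenzyl chloride, COc1ccc(CCl)cc1
Why: Williamson etherification in which the primary alkoxide forms and alkylates far faster than the hindered tertiary one, so one equivalent of base leaves the tertiary hydroxyl free for arylation.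

Step 4
Reactants: 7 1-iodo-3,5-dimethoxybenzene
Product: 9 (3,5-dimethoxyphenyl)(2,4,6-trimethoxyphenyl)iodonium tosylate, via hydroxy(tosyloxy)iodoarene 8 (not isolated)
Conditions: mCPBA, TsOH·H2O, MeCN, 0 °C → rt; then 1,3,5-trimethoxybenzene, rt; Et2O trituration
Reagents that add atoms: 4-methylbenzenesulfonic acid monohydrate, Cc1ccc(S(=O)(=O)O)cc1.O; 1,3,5-trimethoxybenzene, COc1cc(OC)cc(OC)c1
Why: One-pot oxidation of the aryl iodide to a trivalent iodine species and electrophilic ligation by the most nucleophilic arene present, a known entry to aryl(trimethoxyphenyl)iodonium salts whose trimethoxyphenyl group later acts as the non-transferred ligand.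

Step 5
Reactants: 6 (2S,3R)-1-[(4-methoxybenzyl)oxy]-3,7-dimethyl-2-[4-(trimethylsilyl)but-3-yn-1-yl]oct-6-en-3-ol; 9 (3,5-dimethoxyphenyl)(2,4,6-trimethoxyphenyl)iodonium tosylate
Product: 10 (2S,3R)-3-(3,5-dimethoxyphenoxy)-1-[(4-methoxybenzyl)oxy]-3,7-dimethyl-2-[4-(trimethylsilyl)but-3-yn-1-yl]oct-6-ene
Conditions: NaH (1.2 equiv), toluene, rt; then 9 (1.3 equiv), rt → 40 °C
Reagents that add atoms: none
Why: Metal-free O-arylation of a tertiary alkoxide with a diaryliodonium salt (ligand exchange at iodine, then ligand coupling), in which the less electron-rich, unhindered 3,5-dimethoxyphenyl group is transferred and the carbinol C–O bond is never broken, so C10 keeps its configuration.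

Step 6
Reactants: 10 (2S,3R)-3-(3,5-dimethoxyphenoxy)-1-[(4-methoxybenzyl)oxy]-3,7-dimethyl-2-[4-(trimethylsilyl)but-3-yn-1-yl]oct-6-ene
Product: 11 (2S,3R)-3-(3,5-dimethoxyphenoxy)-3,7-dimethyl-2-[4-(trimethylsilyl)but-3-yn-1-yl]oct-6-en-1-ol
Conditions: DDQ, CH2Cl2/pH 7 phosphate buffer, 0 °C → rt
Reagents that add atoms: none
Why: Oxidative cleavage of the 4-methoxybenzyl ether by benzylic hydride abstraction and hydrolysis, to which the trioxygenated aryl ether (no benzylic hydrogen), the alkene and the silylalkyne are inert under buffered conditions.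

Step 7
Reactants: 11 (2S,3R)-3-(3,5-dimethoxyphenoxy)-3,7-dimethyl-2-[4-(trimethylsilyl)but-3-yn-1-yl]oct-6-en-1-ol
Product: 13 (2R,3R)-3-(3,5-dimethoxyphenoxy)-3,7-dimethyl-2-[4-(trimethylsilyl)but-3-yn-1-yl]oct-6-enoic acid, via aldehyde 12 (not isolated)
Conditions: TEMPO (20 mol%), PhI(OAc)2 (2.2 equiv), MeCN/H2O, rt
Reagents that add atoms: water, O
Why: Oxoammonium (TEMPO) oxidation of the primary alcohol through the aldehyde hydrate to the acid in one flask, so the β-aryloxy aldehyde, which would readily lose phenoxide under base, is never isolated, while the near-neutral medium spares alkene, alkyne and arene.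

Step 8
Reactants: 13 (2R,3R)-3-(3,5-dimethoxyphenoxy)-3,7-dimethyl-2-[4-(trimethylsilyl)but-3-yn-1-yl]oct-6-enoic acid
Product: 15 (2R,3R)-5,7-dimethoxy-2-methyl-2-(4-methylpent-3-en-1-yl)-3-[4-(trimethylsilyl)but-3-yn-1-yl]chroman-4-one, via mixed anhydride 14 (not isolated)
Conditions: (CF3CO)2O (1.5 equiv), CH2Cl2, 0 °C; cold aq. NaHCO3 quench
Reagents that add atoms: none
Why: Intramolecular Friedel–Crafts acylation through the mixed trifluoroacetic anhydride, in which the phloroglucinol-type ring closes the pyranone at either of its two equivalent positions ortho to the ether oxygen much faster than alkene or alkyne could react, under short, cold, weakly acidic conditions that should not enolise the ketone, so C1 (chroman C3) is preserved.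

Step 9
Reactants: 15 (2R,3R)-5,7-dimethoxy-2-methyl-2-(4-methylpent-3-en-1-yl)-3-[4-(trimethylsilyl)but-3-yn-1-yl]chroman-4-one; 16 isobutylmagnesium bromide
Product: 17 (2R,3S)-4-isobutyl-5,7-dimethoxy-2-methyl-2-(4-methylpent-3-en-1-yl)-3-[4-(trimethylsilyl)but-3-yn-1-yl]chroman-4-ol (C4 configuration unassigned; either epimer serves)
Conditions: 16 (3 equiv), anhydrous CeCl3 (3 equiv), THF, −78 → −20 °C; aq. NH4Cl
Reagents that add atoms: none
Why: Organocerium 1,2-addition to a hindered, enolisable, electronically deactivated aryl ketone, where the weakly basic cerium reagent suppresses enolisation (hence retro-oxa-Michael opening and C3 epimerisation) and β-hydride reduction; the new carbinol centre is planarised in the next step.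

Step 10
Reactants: 17 (2R,3S)-4-isobutyl-5,7-dimethoxy-2-methyl-2-(4-methylpent-3-en-1-yl)-3-[4-(trimethylsilyl)but-3-yn-1-yl]chroman-4-ol
Product: 18 (2R,3S,4R)-4-isobutyl-5,7-dimethoxy-2-methyl-2-(4-methylpent-3-en-1-yl)-3-[4-(trimethylsilyl)but-3-yn-1-yl]chroman
Conditions: Et3SiH (10 equiv), BF3·OEt2 (2 equiv, promoter), CH2Cl2, −78 → −40 °C
Reagents that add atoms: none
Why: Ionic hydrogenation of a tertiary benzylic alcohol, in which the 2,4,6-trioxygenated benzylic cation formed at low temperature is captured by excess silane on the face trans to the adjacent C3 chain (the usual sense for 3-substituted chroman-4-yl cations, reinforced by the C2 methyl on the same face as that chain), so isobutyl ends up cis to the C3 chain and C1′ is set as R.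

Step 11
Reactants: 18 (2R,3S,4R)-4-isobutyl-5,7-dimethoxy-2-methyl-2-(4-methylpent-3-en-1-yl)-3-[4-(trimethylsilyl)but-3-yn-1-yl]chroman
Product: 19 (2R,3S,4R)-2-{2-[(2R)-3,3-dimethyloxiran-2-yl]ethyl}-4-isobutyl-5,7-dimethoxy-2-methyl-3-[4-(trimethylsilyl)but-3-yn-1-yl]chroman
Conditions: D-fructose-derived Shi ketone (1,2:4,5-di-O-isopropylidene-β-D-erythro-2,3-hexodiulo-2,6-pyranose, 30 mol%), Oxone (2KHSO5·KHSO4·K2SO4), K2CO3, n-Bu4NHSO4, MeCN/dimethoxymethane/aq. Na2B4O7 buffer (pH 10.5), 0 °C
Reagents that add atoms: potassium peroxymonosulfate (active component of Oxone), [K+].[O-]S(=O)(=O)OO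
Why: Shi asymmetric epoxidation by the chiral dioxirane through a spiro transition state, in which the trisubstituted alkene is the only reactive π-bond and the D-fructose-derived ketone dictates the face irrespective of the remote chroman centres, giving the (R)-epoxide at C7.

Step 12
Reactants: 19 (2R,3S,4R)-2-{2-[(2R)-3,3-dimethyloxiran-2-yl]ethyl}-4-isobutyl-5,7-dimethoxy-2-methyl-3-[4-(trimethylsilyl)but-3-yn-1-yl]chroman; 20 vinylmagnesium bromide
Product: 21 (2R,3S,4R)-2-[(3R)-3-(2-hydroxypropan-2-yl)pent-4-en-1-yl]-4-isobutyl-5,7-dimethoxy-2-methyl-3-[4-(trimethylsilyl)but-3-yn-1-yl]chroman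
Conditions: 20 (5 equiv), CuI (30 mol%), THF, −40 → 0 °C; aq. NH4Cl
Reagents that add atoms: none
Why: Copper-catalysed SN2 opening of a trisubstituted epoxide by a vinyl cuprate at the less substituted carbon, where backside attack inverts C7 and frees the tertiary alcohol, giving the (R)-configured vinyl carbinol unit of the target.

Step 13
Reactants: 21 (2R,3S,4R)-2-[(3R)-3-(2-hydroxypropan-2-yl)pent-4-en-1-yl]-4-isobutyl-5,7-dimethoxy-2-methyl-3-[4-(trimethylsilyl)but-3-yn-1-yl]chroman
Product: 22 (2R,3S,4R)-6,8-dibromo-2-[(3R)-3-(2-hydroxypropan-2-yl)pent-4-en-1-yl]-4-isobutyl-5,7-dimethoxy-2-methyl-3-[4-(trimethylsilyl)but-3-yn-1-yl]chroman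
Conditions: NBS (2.05 equiv), MeCN, −20 → 0 °C, dark
Reagents that add atoms: N-bromosuccinimide, O=C1CCC(=O)N1Br
Why: Electrophilic aromatic bromination, in which the two free ring positions are each ortho/para to three oxygen donors and react far faster than the monosubstituted alkene or the silylalkyne, giving regiodefined handles for metalation.

Step 14
Reactants: 22 (2R,3S,4R)-6,8-dibromo-2-[(3R)-3-(2-hydroxypropan-2-yl)pent-4-en-1-yl]-4-isobutyl-5,7-dimethoxy-2-methyl-3-[4-(trimethylsilyl)but-3-yn-1-yl]chroman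
Product: 24 (2R,3S,4R)-2-[(3R)-3-(2-hydroxypropan-2-yl)pent-4-en-1-yl]-4-isobutyl-5,7-dimethoxy-2-methyl-3-[4-(trimethylsilyl)but-3-yn-1-yl]chroman-6,8-dicarbaldehyde, via trilithiated species 23 (not isolated)
Conditions: t-BuLi (5.2 equiv), THF, −78 °C; then DMF (10 equiv), −78 → 0 °C; aq. NH4Cl
Reagents that add atoms: N,N-dimethylformamide, CN(C)C=O
Why: Double bromine–lithium exchange (after deprotonation of the tertiary alcohol) and formylation of both aryllithium sites with DMF, where exchange at −78 °C outruns deprotonation next to the alkyne, each aryllithium is stabilised by two flanking oxygens, and the silyl cap protects the alkyne C–H.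

Step 15
Reactants: 24 (2R,3S,4R)-2-[(3R)-3-(2-hydroxypropan-2-yl)pent-4-en-1-yl]-4-isobutyl-5,7-dimethoxy-2-methyl-3-[4-(trimethylsilyl)but-3-yn-1-yl]chroman-6,8-dicarbaldehyde
Product: 26 (2R,3S,4R)-3-(but-3-yn-1-yl)-5,7-dihydroxy-2-[(3R)-3-(2-hydroxypropan-2-yl)pent-4-en-1-yl]-4-isobutyl-2-methylchroman-6,8-dicarbaldehyde, via silylated bisphenol 25 (not isolated)
Conditions: NaSEt (8 equiv), DMF, 90 °C; cool, then MeOH, K2CO3, rt; aq. HCl to pH 4
Reagents that add atoms: none
Why: Thiolate demethylation (SN2 at methyl) of aryl methyl ethers activated by ortho and para formyl groups, which cannot touch the tertiary alkyl aryl ether of the chroman or the tertiary alcohol as a Lewis acid could, followed in the same flask by base-mediated protodesilylation of the alkynylsilane in methanol.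

Step 16
Reactants: 26 (2R,3S,4R)-3-(but-3-yn-1-yl)-5,7-dihydroxy-2-[(3R)-3-(2-hydroxypropan-2-yl)pent-4-en-1-yl]-4-isobutyl-2-methylchroman-6,8-dicarbaldehyde
Product: 28 CNP0479784.1 (1S,1′R,7R,10R; 4(15),5Z-diene), via butadiene 27 (not isolated)
Conditions: (H2IMes)(PCy3)Cl2Ru=CHPh (second-generation Grubbs catalyst, 2 × 10 mol%), ethylene (1 atm), toluene (1 mM), rt → 60 °C; then argon sparge, 80 °C
Reagents that add atoms: ethylene, C=C
Why: The ruthenium methylidene generated from ethylene adds to the terminal alkyne and, through a ruthenacyclobutene and a vinylcarbene that takes up a second methylene, converts C4≡C5 into the 2-substituted butadiene C15=C4–C5=CH2 (27); the carbene then loads on the monosubstituted diene terminus and undergoes ring-closing metathesis with the C6 vinyl group, releasing ethylene. The closest known reaction type is the ethylene-mediated tandem enyne cross-metathesis/diene ring-closing metathesis used for endo-mode macrocyclic enyne ring closure. The ten-membered carbocycle closes in the endo mode: both alkyne carbons become ring members and C15 stays exocyclic because the 1,1-disubstituted alkene is not engaged by the carbene. No stereocentre is created; the only new stereo-element, the C5=C6 geometry, is controlled by the ring, since the Z alkene is the less strained isomer in a ten-membered ring and metathesis is reversible under these conditions. The step needs endo over exo closure and cyclisation over oligomerisation: ethylene consumes the alkyne before an ene-first exo pathway can operate, the chroman holds the two chains trans (gauche) on the adjacent carbons C1 and C10 so the reacting termini are close, and high dilution together with the hindered α-branched C7 vinyl disfavours intermolecular metathesis. Hydrogen-bonded phenols, aryl aldehydes and the tertiary alcohol are tolerated by ruthenium carbenes, which allows the ring closure to be the last step.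

Compound list
1 | geraniol, (2E)-3,7-dimethylocta-2,6-dien-1-ol | CC(C)=CCC/C(C)=C/CO | starting material
2 | (2R,3R)-2,3-epoxygeraniol, [(2R,3R)-3-methyl-3-(4-methylpent-3-en-1-yl)oxiran-2-yl]methanol | OC[C@H]1O[C@]1(C)CCC=C(C)C | intermediate
3 | (4-bromobut-1-yn-1-yl)trimethylsilane | BrCCC#C[Si](C)(C)C | starting material
4 | [4-(trimethylsilyl)but-3-yn-1-yl]magnesium bromide | Br[Mg]CCC#C[Si](C)(C)C | intermediate
5 | (2S,3R)-3,7-dimethyl-2-[4-(trimethylsilyl)but-3-yn-1-yl]oct-6-ene-1,3-diol | OC[C@@H]([C@](C)(O)CCC=C(C)C)CCC#C[Si](C)(C)C | intermediate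
6 | (2S,3R)-1-[(4-methoxybenzyl)oxy]-3,7-dimethyl-2-[4-(trimethylsilyl)but-3-yn-1-yl]oct-6-en-3-ol | COc1ccc(COC[C@@H]([C@](C)(O)CCC=C(C)C)CCC#C[Si](C)(C)C)cc1 | intermediate
7 | 1-iodo-3,5-dimethoxybenzene | COc1cc(I)cc(OC)c1 | starting material
8 | [hydroxy(tosyloxy)iodo]-3,5-dimethoxybenzene | COc1cc(OC)cc(I(O)OS(=O)(=O)c2ccc(C)cc2)c1 | intermediate
9 | (3,5-dimethoxyphenyl)(2,4,6-trimethoxyphenyl)iodonium tosylate | COc1cc(OC)cc([I+]c2c(OC)cc(OC)cc2OC)c1.Cc1ccc(S(=O)(=O)[O-])cc1 | intermediate
10 | (2S,3R)-3-(3,5-dimethoxyphenoxy)-1-[(4-methoxybenzyl)oxy]-3,7-dimethyl-2-[4-(trimethylsilyl)but-3-yn-1-yl]oct-6-ene | COc1ccc(COC[C@@H]([C@](C)(Oc2cc(OC)cc(OC)c2)CCC=C(C)C)CCC#C[Si](C)(C)C)cc1 | intermediate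
11 | (2S,3R)-3-(3,5-dimethoxyphenoxy)-3,7-dimethyl-2-[4-(trimethylsilyl)but-3-yn-1-yl]oct-6-en-1-ol | OC[C@@H]([C@](C)(Oc1cc(OC)cc(OC)c1)CCC=C(C)C)CCC#C[Si](C)(C)C | intermediate
12 | (2R,3R)-3-(3,5-dimethoxyphenoxy)-3,7-dimethyl-2-[4-(trimethylsilyl)but-3-yn-1-yl]oct-6-enal | O=C[C@@H]([C@](C)(Oc1cc(OC)cc(OC)c1)CCC=C(C)C)CCC#C[Si](C)(C)C | intermediate
13 | (2R,3R)-3-(3,5-dimethoxyphenoxy)-3,7-dimethyl-2-[4-(trimethylsilyl)but-3-yn-1-yl]oct-6-enoic acid | OC(=O)[C@@H]([C@](C)(Oc1cc(OC)cc(OC)c1)CCC=C(C)C)CCC#C[Si](C)(C)C | intermediate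
14 | mixed anhydride of acid 13 and trifluoroacetic acid, (2R,3R) | O=C(OC(=O)C(F)(F)F)[C@@H]([C@](C)(Oc1cc(OC)cc(OC)c1)CCC=C(C)C)CCC#C[Si](C)(C)C | intermediate
15 | (2R,3R)-5,7-dimethoxy-2-methyl-2-(4-methylpent-3-en-1-yl)-3-[4-(trimethylsilyl)but-3-yn-1-yl]chroman-4-one | CC(C)=CCC[C@@]1(C)Oc2cc(OC)cc(OC)c2C(=O)[C@@H]1CCC#C[Si](C)(C)C | intermediate
16 | isobutylmagnesium bromide | CC(C)C[Mg]Br | starting material
17 | (2R,3S)-4-isobutyl-5,7-dimethoxy-2-methyl-2-(4-methylpent-3-en-1-yl)-3-[4-(trimethylsilyl)but-3-yn-1-yl]chroman-4-ol, C4 unassigned | CC(C)=CCC[C@@]1(C)Oc2cc(OC)cc(OC)c2C(O)(CC(C)C)[C@@H]1CCC#C[Si](C)(C)C | intermediate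
18 | (2R,3S,4R)-4-isobutyl-5,7-dimethoxy-2-methyl-2-(4-methylpent-3-en-1-yl)-3-[4-(trimethylsilyl)but-3-yn-1-yl]chroman | CC(C)=CCC[C@@]1(C)Oc2cc(OC)cc(OC)c2[C@H](CC(C)C)[C@@H]1CCC#C[Si](C)(C)C | intermediate
19 | (2R,3S,4R)-2-{2-[(2R)-3,3-dimethyloxiran-2-yl]ethyl}-4-isobutyl-5,7-dimethoxy-2-methyl-3-[4-(trimethylsilyl)but-3-yn-1-yl]chroman | CC1(C)O[C@@H]1CC[C@@]2(C)Oc3cc(OC)cc(OC)c3[C@H](CC(C)C)[C@@H]2CCC#C[Si](C)(C)C | intermediate
20 | vinylmagnesium bromide | C=C[Mg]Br | starting material
21 | (2R,3S,4R)-2-[(3R)-3-(2-hydroxypropan-2-yl)pent-4-en-1-yl]-4-isobutyl-5,7-dimethoxy-2-methyl-3-[4-(trimethylsilyl)but-3-yn-1-yl]chroman | C=C[C@H](C(C)(C)O)CC[C@@]2(C)Oc3cc(OC)cc(OC)c3[C@H](CC(C)C)[C@@H]2CCC#C[Si](C)(C)C | intermediate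
22 | 6,8-dibromo derivative of 21, (2R,3S,4R,3′R) | C=C[C@H](C(C)(C)O)CC[C@@]2(C)Oc3c(Br)c(OC)c(Br)c(OC)c3[C@H](CC(C)C)[C@@H]2CCC#C[Si](C)(C)C | intermediate
23 | 6,8-dilithio lithium alkoxide derived from 22 | C=C[C@H](C(C)(C)O[Li])CC[C@@]2(C)Oc3c([Li])c(OC)c([Li])c(OC)c3[C@H](CC(C)C)[C@@H]2CCC#C[Si](C)(C)C | intermediate
24 | (2R,3S,4R)-2-[(3R)-3-(2-hydroxypropan-2-yl)pent-4-en-1-yl]-4-isobutyl-5,7-dimethoxy-2-methyl-3-[4-(trimethylsilyl)but-3-yn-1-yl]chroman-6,8-dicarbaldehyde | C=C[C@H](C(C)(C)O)CC[C@@]2(C)Oc3c(C=O)c(OC)c(C=O)c(OC)c3[C@H](CC(C)C)[C@@H]2CCC#C[Si](C)(C)C | intermediate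
25 | (2R,3S,4R)-5,7-dihydroxy-2-[(3R)-3-(2-hydroxypropan-2-yl)pent-4-en-1-yl]-4-isobutyl-2-methyl-3-[4-(trimethylsilyl)but-3-yn-1-yl]chroman-6,8-dicarbaldehyde | C=C[C@H](C(C)(C)O)CC[C@@]2(C)Oc3c(C=O)c(O)c(C=O)c(O)c3[C@H](CC(C)C)[C@@H]2CCC#C[Si](C)(C)C | intermediate
26 | (2R,3S,4R)-3-(but-3-yn-1-yl)-5,7-dihydroxy-2-[(3R)-3-(2-hydroxypropan-2-yl)pent-4-en-1-yl]-4-isobutyl-2-methylchroman-6,8-dicarbaldehyde (seco enyne) | C=C[C@H](C(C)(C)O)CC[C@@]2(C)Oc3c(C=O)c(O)c(C=O)c(O)c3[C@H](CC(C)C)[C@@H]2CCC#C | intermediate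
27 | (2R,3S,4R)-5,7-dihydroxy-2-[(3R)-3-(2-hydroxypropan-2-yl)pent-4-en-1-yl]-4-isobutyl-2-methyl-3-(3-methylidenepent-4-en-1-yl)chroman-6,8-dicarbaldehyde | C=C[C@H](C(C)(C)O)CC[C@@]2(C)Oc3c(C=O)c(O)c(C=O)c(O)c3[C@H](CC(C)C)[C@@H]2CCC(=C)C=C | intermediate
28 | CNP0479784.1: ten-membered 4(15),5Z-diene carbocycle trans-fused at C1/C10 to the 6,8-diformyl-5,7-dihydroxy-4-isobutylchroman, (1S,1′R,7R,10R) | C=C1/C=C\[C@H](C(C)(C)O)CC[C@@]2(C)Oc3c(C=O)c(O)c(C=O)c(O)c3[C@H](CC(C)C)[C@@H]2CC1 | target

Total step count: 16. Longest linear sequence: 15 steps (geraniol 1 to target 28 through steps 1–3 and 5–16); iodonium salt 9 is made in one side step (step 4).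

Steps most likely to fail

Step 16 (ring-closing enyne metathesis). Once the alkyne has been turned into the open-chain butadiene, closure of the strained ten-membered ring may be slower than intermolecular metathesis, or the carbene may be sequestered by the chelating hydroxy-aldehyde units, so the sequence stalls or oligomerises. The fallback sets out from dialdehyde 24, before the phenols are unmasked, and separates the two metathesis events. Protodesilylation (K2CO3, MeOH) would give the terminal alkyne bis(methyl ether) F1. Cross-metathesis with ethylene alone ((H2IMes)(PCy3)Cl2Ru=CHPh, ethylene, CH2Cl2, rt) would give the isolated butadiene bis(methyl ether) F2. This would be closed as an ordinary diene–alkene ring-closing metathesis with the phosphine-free carbene (H2IMes)Cl2Ru=CH(C6H4-2-OiPr) at high dilution under an argon purge to the macrocyclic bis(methyl ether) F3. Thiolate demethylation (NaSEt, DMF, 90 °C) then comes back to the route at target 28.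

Step 10 (ionic hydrogenation). The benzylic cation may lose the proton on C3, which would erase the C1 configuration on reprotonation, or be captured intramolecularly by the trisubstituted alkene before hydride arrives; facial selectivity may also be lower than expected. The fallback sets out from chromanone 15 and avoids acid and the free cation by passing through an o-quinone methide under basic conditions. Chelation-controlled cleavage of the methyl ether peri to the ketone (BCl3, CH2Cl2, −78 °C) would give the 5-hydroxychromanone F4, and Boc2O with catalytic DMAP the aryl tert-butyl carbonate F5. Addition of 16 (1.05 equiv, with CeCl3) at −78 °C gives an alkoxide that, on warming, takes over the carbonate group and expels tert-butyl carbonate to form the o-quinone methide F6. LiBH4, added before warming, reduces F6 in the same flask by conjugate hydride addition at the benzylic carbon anti to the C3 chain, giving the 5-hydroxy-4-isobutylchroman F7. Methylation (MeI, K2CO3, acetone) comes back to the route at 18.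

Step 5 (O-arylation). Ligand exchange and coupling at iodine may be too slow with the hindered tertiary alkoxide, so that base-induced decomposition of the salt (aryne formation, ligand scrambling) or silyl loss from the alkyne consumes the partners. The fallback sets out from alcohol 6 and forms the same C–O bond by nucleophilic aromatic substitution on a chromium-activated arene. The complex (η6-1-fluoro-3,5-dimethoxybenzene)Cr(CO)3 F8, made from 1-fluoro-3,5-dimethoxybenzene and Cr(CO)6 in Bu2O/THF at reflux, would be treated with the potassium alkoxide of 6 (KH, THF, 0 °C → rt). Addition–elimination with loss of fluoride would give the Cr(CO)3 complex of ether 10 F9. Oxidative decomplexation (I2, THF, 0 °C) comes back to the route at 10.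

Further compounds
F1 | step 16 | (2R,3S,4R)-3-(but-3-yn-1-yl)-2-[(3R)-3-(2-hydroxypropan-2-yl)pent-4-en-1-yl]-4-isobutyl-5,7-dimethoxy-2-methylchroman-6,8-dicarbaldehyde | C=C[C@H](C(C)(C)O)CC[C@@]2(C)Oc3c(C=O)c(OC)c(C=O)c(OC)c3[C@H](CC(C)C)[C@@H]2CCC#C
F2 | step 16 | (2R,3S,4R)-2-[(3R)-3-(2-hydroxypropan-2-yl)pent-4-en-1-yl]-4-isobutyl-5,7-dimethoxy-2-methyl-3-(3-methylidenepent-4-en-1-yl)chroman-6,8-dicarbaldehyde | C=C[C@H](C(C)(C)O)CC[C@@]2(C)Oc3c(C=O)c(OC)c(C=O)c(OC)c3[C@H](CC(C)C)[C@@H]2CCC(=C)C=C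
F3 | step 16 | bis(methyl ether) of target 28 | C=C1/C=C\[C@H](C(C)(C)O)CC[C@@]2(C)Oc3c(C=O)c(OC)c(C=O)c(OC)c3[C@H](CC(C)C)[C@@H]2CC1
F4 | step 10 | (2R,3R)-5-hydroxy-7-methoxy-2-methyl-2-(4-methylpent-3-en-1-yl)-3-[4-(trimethylsilyl)but-3-yn-1-yl]chroman-4-one | CC(C)=CCC[C@@]1(C)Oc2cc(OC)cc(O)c2C(=O)[C@@H]1CCC#C[Si](C)(C)C
F5 | step 10 | tert-butyl carbonate of F4 at the 5-oxygen | CC(C)=CCC[C@@]1(C)Oc2cc(OC)cc(OC(=O)OC(C)(C)C)c2C(=O)[C@@H]1CCC#C[Si](C)(C)C
F6 | step 10 | o-quinone methide (4-isobutyl C4=C4a, C5=O), formed and reduced in the flask | CC(C)=CCC[C@@]1(C)OC2=CC(OC)=CC(=O)C2=C(CC(C)C)[C@@H]1CCC#C[Si](C)(C)C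
F7 | step 10 | (2R,3S,4R)-4-isobutyl-7-methoxy-2-methyl-2-(4-methylpent-3-en-1-yl)-3-[4-(trimethylsilyl)but-3-yn-1-yl]chroman-5-ol | CC(C)=CCC[C@@]1(C)Oc2cc(OC)cc(O)c2[C@H](CC(C)C)[C@@H]1CCC#C[Si](C)(C)C
F8 | step 5 | (η6-1-fluoro-3,5-dimethoxybenzene)Cr(CO)3, written as its components | COc1cc(F)cc(OC)c1.[Cr].[C-]#[O+].[C-]#[O+].[C-]#[O+]
F9 | step 5 | Cr(CO)3 complex of ether 10 on the dimethoxyphenoxy ring, written as its components | COc1ccc(COC[C@@H]([C@](C)(Oc2cc(OC)cc(OC)c2)CCC=C(C)C)CCC#C[Si](C)(C)C)cc1.[Cr].[C-]#[O+].[C-]#[O+].[C-]#[O+]
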